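A G that leaves by the first step can still become J, and a G that leaves by the third step cannot, so we want to know how the charge divides at that fork.

all flasks: G 0.050 M; Q 10 mol%; time 2.0 d
- west: temperature 35 °C
- south-west: temperature 60 °C
- south: temperature 85 °C

    G → X (k1 = 0.13 /h, Ea1 = 103 kJ/mol)
    Q + X → Q + J (k2 = 100 /M/h, Ea2 = 63.0 kJ/mol)
    2 G → G2 (k3 = 36 /M/h, Ea3 = 79.0 kJ/mol)
    (constants at 60 °C)

- in percentages every species weighs as the G in it: one G2 counts as two
- a doubled species enters its step squared and goes two at a time
- at 60 °C the constants are as listed, elsewhere as the activation energies make them

- the best flask by amount of J, in percent of the G charged; "all alike" if 1.5 percentage points covers them all (west / south-west / south / all alike)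
- amount of J at the end, in percent of the G charged, west
- amount of J at the end, in percent of the G charged, south-west
- amount of J at the end, in percent of the G charged, south

Write g for the fraction of the charge still present as G. At the start of the south-west flask, the first step removes 0.13 /h of the charge and the third 3.60 /h, so the third runs faster than the first. The ratio of these two starting rates we call the split, the selectivity factor of the fork: 27.7.

A first answer for the share of the south-west charge reaching X is one over one plus the split, 3.48%. We put that back in, because the first step slows as g and the third as g squared, so the running ratio is the split times g. At g = 0.5 in the south-west flask, the share of the G then leaving that goes to X is 6.73%. Summed down to g = 0, the accumulated slowing gives a ceiling: the logarithm of one plus the split, divided by the split, for the south-west flask 12.1%.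

The third step's activation energy is lower than the first's, so heat lowers the split: 55.9 in the west flask and 15.1 in the south flask. Their ceilings are 7.23% and 18.4%, and the south ceiling is the highest.

A ceiling needs the charge used up. The quantity g over one plus split times g decays with the first step's constant, which in the west flask is 0.00636 /h. That leaves 4.69% as G in the west flask and sends 4.93% through X, so we expect J somewhat below that. The south-west flask keeps 0.00681% as G, and we take it and the south flask at their ceilings.

The forecast says south, with 4.4%, 12.1% and 18.4% for west, south-west and south, holding that “the share going through X to J rises with temperature and south wins”. Our hand figure for the west flask stops at a bound, while the forecast names a value.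

The simulation gives south, with 4.33%, 12.1% and 18.4%.

Now cut the south-west charge to 0.013 M, holding the loading and the time. At one temperature the split goes with the charge, so in this flask it falls to 7.20 and the ceiling rises to 29.2%. The forecast's 12.1% was made for the full charge; at this charge the run gives 29.0% of J, with 0.198% still X and 0.024% still G, and that J is more than the 18.4% of the south flask at full charge.

(The numbers stand for no real mixture.)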